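**Retrosynthetic overview**
1. Feature: chain atoms C2–C7 (C1 sits on guaiacyl ring A, C7 on syringyl ring B) carry oxygen only at C3 and C5, syn (3R,5S). With C7 as an aldehyde carbon and C2 as CH2Cl, this is a 6-chloro-2,4,6-trideoxy-D-erythro-hexose. Its two ends are chemically different although the target is almost meso.
2. Last disconnection: hydrogenolysis of a C3,C5,C7-triacetate bis(benzyl ether) erases the C7 oxygen and frees both phenols.
3. C1–C2 comes from CuI-catalysed opening of the C2–C3 oxirane by the ring A benzylic Grignard reagent. C7–ring B comes from aryl Grignard addition to the lactol carbon.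
4. C3–C4, C5–C6 and O3–C7 come from one aldolase-catalysed tandem aldol of chloroacetaldehyde with two acetaldehydes.
5. Ring order: the oxane lactol is built in step 1 and opened in step 3; the oxirane is built in step 4 and opened in step 8. Rings A and B are bought.

Key step: step 1

Remark: target numbering is used for the chain throughout. The C7 carbinol made in step 3 is carried as an epimer mixture because step 11 erases it, and the CIP letters at C3 and C5 change with the neighbouring groups although no bond at these centres is touched after step 1.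

Step 1
Reactants: 1 chloroacetaldehyde (commercial aqueous solution); 2 acetaldehyde (two equivalents)
Product: 5 6-chloro-2,4,6-trideoxy-D-erythro-hexopyranose [(4R,6S)-6-(chloromethyl)oxane-2,4-diol; anomer mixture], via (S)-4-chloro-3-hydroxybutanal 3 (not isolated), via (3R,5S)-6-chloro-3,5-dihydroxyhexanal 4 (not isolated)
Conditions: 2-deoxy-D-ribose-5-phosphate aldolase (recombinant E. coli cell-free lysate), aq. NaHCO3 buffer pH 7.2–7.5, 25 °C, slow co-feed of 1 and 2 (2.1 equiv); acetone precipitation of protein, EtOAc extraction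
Reagents that add atoms: none
Why: The active-site lysine condenses with 2 to an enamine that adds to the aldehyde of 1 (bond C3–C4), and after hydrolysis the released 3 is the acceptor for a second enamine (bond C5–C6) to give 4. This is the known sequential aldol reaction of this aldolase with α-substituted acetaldehyde acceptors, run on its standard substrate pair. The one ring closes by 6-exo-trig addition of the C3 hydroxyl to the C7 aldehyde, and because the oxane lactol hides the aldehyde, chain growth ends after two additions. C3 (set first) and C5 (set second) are both fixed by the enzyme pocket, which offers the same face of each acceptor carbonyl to the bound enamine, so the syn relationship and the absolute sense come from the catalyst and not from the substrate. The step needs cross- over self-aldol selectivity: 2 is the only competent enamine donor present, the α-chlorine makes 1 the more electrophilic acceptor, and slow co-feeding keeps both aldehydes dilute so that acetaldehyde self-trimerisation and alkylative loss of enzyme activity stay small.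

Step 2
Reactants: 6 4-bromo-2,6-dimethoxyphenol
Product: 7 2-(benzyloxy)-5-bromo-1,3-dimethoxybenzene
Conditions: BnBr, K2CO3, DMF, 60 °C
Reagents that add atoms: benzyl bromide, BrCc1ccccc1
Why: Williamson etherification of the phenoxide masks the acidic phenol so that the aryl bromide can be converted into a Grignard reagent; no stereocentre is involved.

Step 3
Reactants: 5 6-chloro-2,4,6-trideoxy-D-erythro-hexopyranose (dried by toluene azeotrope); 7 2-(benzyloxy)-5-bromo-1,3-dimethoxybenzene (3.5 equiv)
Product: 9 (3S,5S)-1-[4-(benzyloxy)-3,5-dimethoxyphenyl]-6-chlorohexane-1,3,5-triol (C1 epimers; hexane C1 = target C7), via [4-(benzyloxy)-3,5-dimethoxyphenyl]magnesium bromide 8 (not isolated)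
Conditions: 7, Mg, cat. I2, THF, reflux; then 5 in THF added at 0 °C, 0 °C to rt; aq. NH4Cl
Reagents that add atoms: magnesium, [Mg] (kept only in 8; it leaves on work-up)
Why: Grignard addition to a lactol: two equivalents of 8 deprotonate the two hydroxyls, the magnesium lactolate opens to its aldehyde form and a third equivalent adds at C7, while the magnesium alkoxide of the chlorohydrin does not close at or below room temperature; the new C7 carbinol forms without control, which is harmless because it is removed in step 11, and C3 and C5 are untouched.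

Step 4
Reactants: 9 (3S,5S)-1-[4-(benzyloxy)-3,5-dimethoxyphenyl]-6-chlorohexane-1,3,5-triol
Product: 10 (3S)-1-[4-(benzyloxy)-3,5-dimethoxyphenyl]-4-[(2S)-oxiran-2-yl]butane-1,3-diol (C1 epimers)
Conditions: K2CO3, MeOH, 0 °C to rt
Reagents that add atoms: none
Why: Intramolecular Williamson reaction (3-exo-tet) of the chlorohydrin, the most acidic alcohol of 9, displaces the primary chloride at C2, so the C3–O bond and its configuration are kept, and the mild carbonate base at low temperature gives the C7 hydroxyl little chance to attack the new oxirane.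

Step 5
Reactants: 10 (3S)-1-[4-(benzyloxy)-3,5-dimethoxyphenyl]-4-[(2S)-oxiran-2-yl]butane-1,3-diol
Product: 11 (2S)-2-{(2R)-4-[4-(benzyloxy)-3,5-dimethoxyphenyl]-2,4-bis[(tert-butyldimethylsilyl)oxy]butyl}oxirane (epimers at the benzylic carbon)
Conditions: TBSCl (3 equiv), imidazole, cat. DMAP, DMF, rt
Reagents that add atoms: tert-butyldimethylsilyl chloride, CC(C)(C)[Si](C)(C)Cl
Why: Imidazole-promoted silylation caps O5 and O7, which would otherwise consume two equivalents of the benzylic Grignard reagent and could open the oxirane from within (6-exo attack of O7 on C3); the oxirane tolerates these near-neutral conditions.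

Step 6
Reactants: 12 vanillyl alcohol
Product: 13 [4-(benzyloxy)-3-methoxyphenyl]methanol
Conditions: BnBr, K2CO3, acetone, reflux
Reagents that add atoms: benzyl bromide, BrCc1ccccc1
Why: Chemoselective Williamson etherification, since carbonate deprotonates only the phenol, which is far more acidic than the benzylic alcohol.

Step 7
Reactants: 13 [4-(benzyloxy)-3-methoxyphenyl]methanol
Product: 14 1-(benzyloxy)-4-(chloromethyl)-2-methoxybenzene
Conditions: SOCl2, CH2Cl2, 0 °C; used promptly
Reagents that add atoms: thionyl chloride, O=S(Cl)Cl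
Why: Chlorodehydroxylation through the chlorosulfite ester is fast at 0 °C for an electron-rich benzylic alcohol and leaves the aryl benzyl ether intact.

Step 8
Reactants: 11 bis-silylated oxirane; 14 1-(benzyloxy)-4-(chloromethyl)-2-methoxybenzene (2 equiv)
Product: 16 (3R,5R)-1-[4-(benzyloxy)-3-methoxyphenyl]-7-[4-(benzyloxy)-3,5-dimethoxyphenyl]-5,7-bis[(tert-butyldimethylsilyl)oxy]heptan-3-ol (C7 epimers), via [4-(benzyloxy)-3-methoxybenzyl]magnesium chloride 15 (not isolated)
Conditions: 14 added slowly to excess Mg turnings, 2-MeTHF, 0 °C; then CuI (10 mol %), 11, −30 to 0 °C; aq. NH4Cl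
Reagents that add atoms: magnesium, [Mg] (kept only in 15; it leaves on work-up)
Why: Copper-catalysed Grignard opening of a terminal epoxide proceeds by SN2 attack at the unhindered C2 and forms C1–C2 without touching the C3–O bond, so C3 keeps its configuration; slow addition to excess magnesium in 2-MeTHF limits Wurtz coupling, and silyl and benzyl ethers are inert.

Step 9
Reactants: 16 bis-silyl ether alcohol
Product: 17 (3R,5R)-1-[4-(benzyloxy)-3-methoxyphenyl]-7-[4-(benzyloxy)-3,5-dimethoxyphenyl]heptane-3,5,7-triol (target numbering; C7 epimers)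
Conditions: TBAF (3 equiv), THF, rt
Reagents that add atoms: none
Why: Fluoride-driven desilylation works in a non-acidic medium and so avoids ionising the electron-rich benzylic C7–O bond, which under acid could be captured by O3 to give an oxane.

Step 10
Reactants: 17 triol
Product: 18 (3R,5R)-1-[4-(benzyloxy)-3-methoxyphenyl]-7-[4-(benzyloxy)-3,5-dimethoxyphenyl]heptane-3,5,7-triyl triacetate (C7 epimers)
Conditions: Ac2O, pyridine, cat. DMAP, CH2Cl2, rt
Reagents that add atoms: acetic anhydride, CC(=O)OC(C)=O
Why: DMAP-catalysed acylation esterifies the three secondary alcohols while both phenols remain benzyl ethers, and no C–O bond at a stereocentre is broken.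

Step 11
Reactants: 18 triacetate
Product: 19 (3R,5S)-1-(4-hydroxy-3-methoxyphenyl)-7-(4-hydroxy-3,5-dimethoxyphenyl)heptane-3,5-diyl diacetate (target)
Conditions: H2 (1–4 bar), 10% Pd/C, EtOAc/AcOH 4:1, 25–40 °C
Reagents that add atoms: none
Why: Catalytic hydrogenolysis cleaves only benzylic C–O bonds, namely the two ArO–CH2Ph ethers and the C7–OAc bond (activated by electron-rich ring B, more so once its para phenol is free), whereas the C3 and C5 acetates have no benzylic bond and stay, leaving the (3R,5S) diacetate.

**Compound list**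
1 | chloroacetaldehyde | O=CCCl | starting material
2 | acetaldehyde | CC=O | starting material
3 | (S)-4-chloro-3-hydroxybutanal | O=CC[C@H](O)CCl | intermediate
4 | (3R,5S)-6-chloro-3,5-dihydroxyhexanal | O=CC[C@H](O)C[C@H](O)CCl | intermediate
5 | 6-chloro-2,4,6-trideoxy-D-erythro-hexopyranose, (4R,6S)-6-(chloromethyl)oxane-2,4-diol | OC1C[C@H](O)C[C@@H](CCl)O1 | intermediate
6 | 4-bromo-2,6-dimethoxyphenol | COc1cc(Br)cc(OC)c1O | starting material
7 | 2-(benzyloxy)-5-bromo-1,3-dimethoxybenzene | COc1cc(Br)cc(OC)c1OCc1ccccc1 | intermediate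
8 | [4-(benzyloxy)-3,5-dimethoxyphenyl]magnesium bromide | COc1cc([Mg]Br)cc(OC)c1OCc1ccccc1 | intermediate
9 | (3S,5S)-1-[4-(benzyloxy)-3,5-dimethoxyphenyl]-6-chlorohexane-1,3,5-triol | OC(C[C@H](O)C[C@H](O)CCl)c1cc(OC)c(OCc2ccccc2)c(OC)c1 | intermediate
10 | (3S)-1-[4-(benzyloxy)-3,5-dimethoxyphenyl]-4-[(2S)-oxiran-2-yl]butane-1,3-diol | OC(C[C@H](O)C[C@H]1CO1)c1cc(OC)c(OCc2ccccc2)c(OC)c1 | intermediate
11 | (2S)-2-{(2R)-4-[4-(benzyloxy)-3,5-dimethoxyphenyl]-2,4-bis[(tert-butyldimethylsilyl)oxy]butyl}oxirane | CC(C)(C)[Si](C)(C)OC(C[C@H](O[Si](C)(C)C(C)(C)C)C[C@H]1CO1)c1cc(OC)c(OCc2ccccc2)c(OC)c1 | intermediate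
12 | vanillyl alcohol | COc1cc(CO)ccc1O | starting material
13 | [4-(benzyloxy)-3-methoxyphenyl]methanol | COc1cc(CO)ccc1OCc1ccccc1 | intermediate
14 | 1-(benzyloxy)-4-(chloromethyl)-2-methoxybenzene | COc1cc(CCl)ccc1OCc1ccccc1 | intermediate
15 | [4-(benzyloxy)-3-methoxybenzyl]magnesium chloride | COc1cc(C[Mg]Cl)ccc1OCc1ccccc1 | intermediate
16 | (3R,5R)-1-[4-(benzyloxy)-3-methoxyphenyl]-7-[4-(benzyloxy)-3,5-dimethoxyphenyl]-5,7-bis[(tert-butyldimethylsilyl)oxy]heptan-3-ol | COc1cc(CC[C@H](C[C@H](CC(O[Si](C)(C)C(C)(C)C)c2cc(OC)c(OCc3ccccc3)c(OC)c2)O[Si](C)(C)C(C)(C)C)O)ccc1OCc1ccccc1 | intermediate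
17 | (3R,5R)-1-[4-(benzyloxy)-3-methoxyphenyl]-7-[4-(benzyloxy)-3,5-dimethoxyphenyl]heptane-3,5,7-triol | COc1cc(CC[C@H](C[C@H](CC(O)c2cc(OC)c(OCc3ccccc3)c(OC)c2)O)O)ccc1OCc1ccccc1 | intermediate
18 | (3R,5R)-1-[4-(benzyloxy)-3-methoxyphenyl]-7-[4-(benzyloxy)-3,5-dimethoxyphenyl]heptane-3,5,7-triyl triacetate | COc1cc(CC[C@H](C[C@H](CC(OC(C)=O)c2cc(OC)c(OCc3ccccc3)c(OC)c2)OC(C)=O)OC(C)=O)ccc1OCc1ccccc1 | intermediate
19 | (3R,5S)-1-(4-hydroxy-3-methoxyphenyl)-7-(4-hydroxy-3,5-dimethoxyphenyl)heptane-3,5-diyl diacetate | COc1cc(CC[C@H](C[C@H](CCc2cc(OC)c(O)c(OC)c2)OC(C)=O)OC(C)=O)ccc1O | target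

**Total step count:** 11. **Longest linear sequence:** 8 (steps 1, 3, 4, 5, 8, 9, 10, 11; the branch through step 2 is equally long).

**Steps most likely to fail**

1. Step 8. Wurtz-type homocoupling during magnesium insertion into the electron-rich benzylic chloride, and halide opening of the oxirane by magnesium salts, could starve the coupling. The fallback replaces the Grignard reagent by a sulfone-stabilised carbanion; it sets out from 14 and 11 and returns at 16.
   - 14 is treated with PhSO2Na in DMF to give 1-(benzyloxy)-2-methoxy-4-[(phenylsulfonyl)methyl]benzene F1.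
   - F1 is deprotonated with n-BuLi in THF at −78 °C and opens 11 at C2, with BF3·OEt2 assistance if needed, to give the C1-phenylsulfonyl derivative of 16 F2, a γ-hydroxy sulfone that cannot undergo olefin-forming elimination.
   - Reductive desulfonylation with Mg in MeOH then gives 16 with benzyl and silyl ethers intact.

2. Step 3. Possible failures are incomplete opening of a poorly soluble magnesium lactolate, β-elimination or retro-aldol cleavage of the unprotected aldolate, and early oxirane closure followed by aryl attack. The fallback uses a lactol with a single acidic hydrogen; it sets out from 5 and returns at 11.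
   - 5 is oxidised with NaOCl/AcOH in water to (4R,6S)-6-(chloromethyl)-4-hydroxyoxan-2-one F3.
   - F3 is silylated (TBSCl, imidazole, DMF) to (4R,6S)-4-[(tert-butyldimethylsilyl)oxy]-6-(chloromethyl)oxan-2-one F4.
   - F4 is reduced with i-Bu2AlH in toluene at −78 °C to (4R,6S)-4-[(tert-butyldimethylsilyl)oxy]-6-(chloromethyl)oxan-2-ol F5.
   - F5 takes up 8 (2.2 equiv, THF, 0 °C) to give (3S,5S)-1-[4-(benzyloxy)-3,5-dimethoxyphenyl]-3-[(tert-butyldimethylsilyl)oxy]-6-chlorohexane-1,5-diol F6.
   - K2CO3 in MeOH closes F6 to (3S)-1-[4-(benzyloxy)-3,5-dimethoxyphenyl]-3-[(tert-butyldimethylsilyl)oxy]-4-[(2S)-oxiran-2-yl]butan-1-ol F7.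
   - Silylation of the remaining benzylic hydroxyl of F7 gives 11.

3. Step 11. The reduction could stall after debenzylation with the benzylic acetate still in place, or the benzylic position could be captured by solvent. The fallback separates the two tasks; it sets out from 18 and returns at 19.
   - Ionic hydrogenation of 18 (Et3SiH, TFA, CH2Cl2, 0 °C) ionises only the electron-rich benzylic acetate. All other oxygens are acylated and cannot cyclise onto C7. The product is (3R,5S)-1-[4-(benzyloxy)-3-methoxyphenyl]-7-[4-(benzyloxy)-3,5-dimethoxyphenyl]heptane-3,5-diyl diacetate F8.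
   - Plain debenzylation of F8 (H2, Pd/C, EtOAc, rt) then gives 19.

**Further compounds**
F1 | step 8 | 1-(benzyloxy)-2-methoxy-4-[(phenylsulfonyl)methyl]benzene | COc1cc(CS(=O)(=O)c2ccccc2)ccc1OCc1ccccc1
F2 | step 8 | C1-phenylsulfonyl derivative of 16 (C1 and C7 epimers) | COc1cc(C(C[C@H](C[C@H](CC(O[Si](C)(C)C(C)(C)C)c2cc(OC)c(OCc3ccccc3)c(OC)c2)O[Si](C)(C)C(C)(C)C)O)S(=O)(=O)c2ccccc2)ccc1OCc1ccccc1
F3 | step 3 | (4R,6S)-6-(chloromethyl)-4-hydroxyoxan-2-one | O=C1C[C@H](O)C[C@@H](CCl)O1
F4 | step 3 | (4R,6S)-4-[(tert-butyldimethylsilyl)oxy]-6-(chloromethyl)oxan-2-one | O=C1C[C@H](O[Si](C)(C)C(C)(C)C)C[C@@H](CCl)O1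
F5 | step 3 | (4R,6S)-4-[(tert-butyldimethylsilyl)oxy]-6-(chloromethyl)oxan-2-ol | OC1C[C@H](O[Si](C)(C)C(C)(C)C)C[C@@H](CCl)O1
F6 | step 3 | (3S,5S)-1-[4-(benzyloxy)-3,5-dimethoxyphenyl]-3-[(tert-butyldimethylsilyl)oxy]-6-chlorohexane-1,5-diol | OC(C[C@H](O[Si](C)(C)C(C)(C)C)C[C@H](O)CCl)c1cc(OC)c(OCc2ccccc2)c(OC)c1
F7 | step 3 | (3S)-1-[4-(benzyloxy)-3,5-dimethoxyphenyl]-3-[(tert-butyldimethylsilyl)oxy]-4-[(2S)-oxiran-2-yl]butan-1-ol | OC(C[C@H](O[Si](C)(C)C(C)(C)C)C[C@H]1CO1)c1cc(OC)c(OCc2ccccc2)c(OC)c1
F8 | step 11 | (3R,5S)-1-[4-(benzyloxy)-3-methoxyphenyl]-7-[4-(benzyloxy)-3,5-dimethoxyphenyl]heptane-3,5-diyl diacetate | COc1cc(CC[C@H](C[C@H](CCc2cc(OC)c(OCc3ccccc3)c(OC)c2)OC(C)=O)OC(C)=O)ccc1OCc1ccccc1
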